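By 74 min the readings of cedar and elm have levelled off, cedar up 4.00 mM and elm down 7.00 mM since 55 min, and before I spend E on larch I want to know what share of it will come back as X. Larch has a third of oak's E, twice its Q and the same J. If the share looks good I leave J as it is; if it looks poor I add J, as elm did.

| flask | E | Q | J | X | time |
|---|---|---|---|---|---|
| oak | 0.600 M | 1.20 M | 0.0180 M |  |  |
| cedar | 0.240 M | 0.840 M | 0.0180 M |  |  |
| alder | 0.600 M | 1.20 M | 0.0180 M | 0.300 M |  |
| elm | 0.600 M | 1.20 M | 0.0360 M |  |  |
| larch | 0.200 M | 2.40 M | 0.0180 M |  | 74 min |

| run | time / min | [X] / M |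
|---|---|---|
| oak run | 4.2 | 0.022 |
| oak run | 13 | 0.073 |
| oak run | 24 | 0.123 |
| oak run | 39 | 0.193 |
| oak run | 55 | 0.237 |
| oak run | 74 | 0.258 |
| cedar run | 4.2 | 0.013 |
| cedar run | 13 | 0.054 |
| cedar run | 24 | 0.094 |
| cedar run | 39 | 0.137 |
| cedar run | 55 | 0.166 |
| cedar run | 74 | 0.170 |
| alder run | 4.2 | 0.319 |
| alder run | 13 | 0.374 |
| alder run | 24 | 0.428 |
| alder run | 39 | 0.495 |
| alder run | 55 | 0.535 |
| alder run | 74 | 0.564 |
| elm run | 4.2 | 0.042 |
| elm run | 13 | 0.142 |
| elm run | 24 | 0.244 |
| elm run | 39 | 0.321 |
| elm run | 55 | 0.349 |
| elm run | 74 | 0.342 |

(standard deviation of a reading: 0.003 M)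

- Overall: E + Q -> X, with J as catalyst.
- Constant volume, constant temperature.
- What is held in complexes is read along with the free species.
- "The second partner" is Q.
- An order is taken over about fifteen percent of the charge, up and down.

* order of the initial rate in [J], near the charge of the oak run, the rate being that where two percent of its E are X
* X in the larch run at 74 min, as a share of the E charged

From 4.2 min to 24 min, elm gains 2.00 times the X that oak gains, so I take the order in J as about 1.00. But at 74 min elm holds 1.33 times oak's X, which is less than that early gain. Alder's gain by then, 44.0 % of its E, sits beside oak's 43.0 %, so added X does not seem to hold the flask back.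

I read this as E leaving by a route that avoids J, and I follow one molecule of E: it ends in X or goes the other way, with odds set by the two rates. Cedar holds 0.412 of E outside X for each X made: this is the waste per X. Elm's is 0.754. From 4.2 min to 24 min, cedar gains 0.802 times the X that oak gains, so elm's early rate is 2.49 times cedar's, and elm's E charge is 2.50 times cedar's. If waste times rate hangs on E and on neither Q nor J, it grows as the E charge to the power 1.66.

If lower E cost cedar nothing, cedar against oak gives an order in Q of 0.619; any such cost makes that order smaller. Scaling from cedar on these two assumptions, I estimate larch's waste per X at 0.159, so I reckon on 86.3 % of its E as X. That is good enough: I leave J as it is.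

The forecast gives 1 for the order in J and 90 % for larch, on other grounds than mine: “Oak stalls near 0.26 M with much E and Q left, so the catalyst is dying.” Its larch figure stands above mine.

The simulation gives 1.0 for the order and 82.3 % for larch, below both figures.

    J + E → JE (7.980 M⁻¹ min⁻¹)
    JE + Q → Wa (1.602 M⁻¹ min⁻¹)
    Wa → X + J (10.98 min⁻¹)
    2 Q ⇌ Q2, settled at all times (9.250 M⁻¹)
    2 E → Jy (0.06300 M⁻¹ min⁻¹)

In larch, J carried E and Q through JE and Wa to X while pairs of E went to Jy beside it, and by 74 min X stood at 82.3 % of the E charged, which leaves 0.215 of E outside X for each X, against my 0.159. In oak, the same count from cedar's 0.412 gives 1.51, and oak's readings give 1.33 at 74 min, with X still climbing.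

The readings are calculated with constants of no real substance, noise included.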